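**Retrosynthetic overview**
1. Target 11 ⇒ open the pyranone at O1–C2 (acid-catalysed C–O cyclodehydration; the only ring made, and made last) ⇒ 1,3-diketone 9.
2. Diketone 9 ⇒ C-acylation of the polyanion of phloroacetophenone 7 with aroyl chloride 6 (3-OTBS as an acid-labile mask).
3. 6 ⇒ hydroxy acid 4 ⇒ C3–O disconnection: direct C–H hydroxylation of 2,4,5-trimethoxybenzoic acid 1 at the position flanked by two OMe groups (new method).
4. Rings A and B are bought intact; only ring C is constructed.

Assumption: the target has no stereocentres (achiral flavone), so no stereocontrol is needed; commercial 7 monohydrate is dried before use.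

**Step 1**
Reactants: 1 2,4,5-trimethoxybenzoic acid
Product: 4 3-hydroxy-2,4,5-trimethoxybenzoic acid, via C3-metalated benzoate 2 (not isolated), via arylboronate 3 (not isolated)
Conditions: n-BuLi/KOt-Bu (3.5 equiv each), THF, −78 °C, 2 h; B(OMe)3 (6 equiv), −78 → 0 °C; AcOH, 30% H2O2, 0 °C → rt; aq. Na2SO3, then HCl work-up
Reagents that add atoms: hydrogen peroxide, OO
Why: Proposed new method: a carboxylate-tolerant, methoxy-flanked meta-C–H hydroxylation of a free benzoic acid — once the acid is its carboxylate, the Li/K superbase removes the only ring proton flanked by two OMe groups (C3: doubly inductively acidified, K+ chelated by both oxygens, and remote from the carboxylate, which under these weakly coordinating conditions repels rather than directs, so C6 is left alone), aryl-metal 2 is trapped as boronate 3, and peroxide oxidation (1,2-aryl shift from B to O at the same carbon) forms the C3–O bond; the closest known reactions are the n-BuLi/KOt-Bu metalation of unprotected 2-methoxybenzoic acid next to OMe (trapped so far with C, Si or halogen electrophiles) and the lithiation–boration–oxidation of 1,3-dimethoxyarenes.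

**Step 2**
Reactants: 4 3-hydroxy-2,4,5-trimethoxybenzoic acid
Product: 6 3-(tert-butyldimethylsilyloxy)-2,4,5-trimethoxybenzoyl chloride, via bis-silyl derivative 5 (not isolated)
Conditions: TBSCl (2.2 equiv), imidazole (2.3 equiv), DMF (cat.), CH2Cl2, rt; then (COCl)2 (1.3 equiv), 0 °C → rt; filter under Ar, concentrate, use crude
Reagents that add atoms: tert-butyldimethylsilyl chloride, CC(C)(C)[Si](C)(C)Cl; oxalyl chloride, O=C(Cl)C(Cl)=O
Why: Imidazole-promoted O-silylation covers both the phenol and the acid, and the Vilsmeier chloride from (COCl)2/DMF converts only the silyl ester into the acid chloride under neutral conditions (TBSCl, CO and CO2 leave), so the hindered aryl TBS ether survives as the mask for the 3'-OH.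

**Step 3**
Reactants: 6 3-(tert-butyldimethylsilyloxy)-2,4,5-trimethoxybenzoyl chloride; 7 2',4',6'-trihydroxyacetophenone
Product: 11 5,7,3'-trihydroxy-2',4',5'-trimethoxyflavone, via tetralithium polyanion 8 (not isolated), via silyloxy diketone 9 (not isolated), via 3'-O-TBS flavone 10 (not isolated)
Conditions: 7, LiHMDS (5 equiv), THF, −78 → −10 °C; 6 (1.0 equiv), −78 °C → rt; evaporate volatiles; H2SO4 (excess over Li), AcOH, 95 °C, 2 h; pour into water
Reagents that add atoms: none
Why: The phenoxide-enolate polyanion of 7 is acylated on carbon by 6 (Claisen-type direct C-acylation, the one-flask equivalent of a Baker–Venkataraman transfer; the fifth equivalent of base takes up the acidic diketone proton), and hot H2SO4/AcOH then makes an ortho-OH attack the enolised aryl ketone with loss of water (cyclodehydration forming the pyranone O1–C2 bond; both ortho-OH groups give the same ring) and cleaves the aryl silyl ether.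

**Compound list**
1 | 2,4,5-trimethoxybenzoic acid | OC(=O)c1cc(OC)c(OC)cc1OC | starting material
2 | lithium 3-potassio-2,4,5-trimethoxybenzoate (C3-metalated benzoate) | [Li+].[K+].[O-]C(=O)c1cc(OC)c(OC)[c-]c1OC | intermediate
3 | lithium 3-(dimethoxyboryl)-2,4,5-trimethoxybenzoate (arylboronate) | [Li+].[O-]C(=O)c1cc(OC)c(OC)c(B(OC)OC)c1OC | intermediate
4 | 3-hydroxy-2,4,5-trimethoxybenzoic acid | OC(=O)c1cc(OC)c(OC)c(O)c1OC | intermediate
5 | tert-butyldimethylsilyl 3-(tert-butyldimethylsilyloxy)-2,4,5-trimethoxybenzoate | COc1cc(C(=O)O[Si](C)(C)C(C)(C)C)c(OC)c(O[Si](C)(C)C(C)(C)C)c1OC | intermediate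
6 | 3-(tert-butyldimethylsilyloxy)-2,4,5-trimethoxybenzoyl chloride | COc1cc(C(Cl)=O)c(OC)c(O[Si](C)(C)C(C)(C)C)c1OC | intermediate
7 | 2',4',6'-trihydroxyacetophenone | CC(=O)c1c(O)cc(O)cc1O | starting material
8 | tetralithium 2-(1-oxidoethenyl)benzene-1,3,5-triolate (polyanion of 7) | [Li+].[Li+].[Li+].[Li+].C=C([O-])c1c([O-])cc([O-])cc1[O-] | intermediate
9 | 1-[3-(tert-butyldimethylsilyloxy)-2,4,5-trimethoxyphenyl]-3-(2,4,6-trihydroxyphenyl)propane-1,3-dione (formed as its lithium salt) | COc1cc(C(=O)CC(=O)c2c(O)cc(O)cc2O)c(OC)c(O[Si](C)(C)C(C)(C)C)c1OC | intermediate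
10 | 3'-(tert-butyldimethylsilyloxy)-5,7-dihydroxy-2',4',5'-trimethoxyflavone | COc1cc(-c2cc(=O)c3c(O)cc(O)cc3o2)c(OC)c(O[Si](C)(C)C(C)(C)C)c1OC | intermediate
11 | 5,7,3'-trihydroxy-2',4',5'-trimethoxyflavone | COc1cc(-c2cc(=O)c3c(O)cc(O)cc3o2)c(OC)c(O)c1OC | target

**Totals**
Total steps: 3. Longest linear sequence: 3 (1 → 4 → 6 → 11; 7 enters at step 3).

**Steps most likely to fail**

Step 1 (proposed new method). Risks: metalation at C6 next to the carboxylate instead of C3, butyl addition to the carboxylate, and over-oxidation of the electron-rich phenol. Fallback (known blocking-group ortho-metalation chemistry), setting out from 1: s-BuLi/TMEDA in THF at −78 °C lithiates ortho to the carboxylate at C6 (reinforced by the 5-OMe), and TMSCl gives 3,4,6-trimethoxy-2-(trimethylsilyl)benzoic acid F1. A second s-BuLi/TMEDA lithiation can then take only the remaining OMe-flanked ring C–H; B(OMe)3 followed by H2O2 gives 5-hydroxy-3,4,6-trimethoxy-2-(trimethylsilyl)benzoic acid F2. Ipso-protodesilylation with TFA in CH2Cl2 (the silyl group sits para to the new OH) returns to the route at 4.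

Step 3. Risks: poor solubility of the polyanion 8, competing O-acylation, and buffering of the acid by lithium salts in the one-flask cyclisation. Fallback, setting out from 7: TBSCl (2.1 equiv) with i-Pr2NEt in CH2Cl2 silylates the two non-chelated phenols to give 2'-hydroxy-4',6'-bis(tert-butyldimethylsilyloxy)acetophenone F4. Its soluble dilithio species (LiHMDS, 3 equiv, THF, −78 °C) is C-acylated with 6 to give 1-[2-hydroxy-4,6-bis(tert-butyldimethylsilyloxy)phenyl]-3-[3-(tert-butyldimethylsilyloxy)-2,4,5-trimethoxyphenyl]propane-1,3-dione F5, which is isolated and purified. H2SO4/AcOH at 95 °C then closes the pyranone and removes all three silyl groups, coming back to the route at 11.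

Step 2. Risks: incomplete silylation of the hindered phenol in CH2Cl2, and loss of the aryl silyl ether if HCl builds up during chlorination. Fallback, setting out from 4: TBSCl/imidazole in DMF gives 5, now isolated by extractive work-up. AcOH/THF/H2O at rt cleaves only the silyl ester to give 3-(tert-butyldimethylsilyloxy)-2,4,5-trimethoxybenzoic acid F3, which is purified. It is then activated under strictly neutral conditions with 1-chloro-N,N,2-trimethylprop-1-enylamine (Ghosez reagent) in CH2Cl2, coming back to the route at 6.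

**Further compounds**
F1 | step 1 | 3,4,6-trimethoxy-2-(trimethylsilyl)benzoic acid | OC(=O)c1c([Si](C)(C)C)c(OC)c(OC)cc1OC
F2 | step 1 | 5-hydroxy-3,4,6-trimethoxy-2-(trimethylsilyl)benzoic acid | OC(=O)c1c([Si](C)(C)C)c(OC)c(OC)c(O)c1OC
F3 | step 2 | 3-(tert-butyldimethylsilyloxy)-2,4,5-trimethoxybenzoic acid | COc1cc(C(=O)O)c(OC)c(O[Si](C)(C)C(C)(C)C)c1OC
F4 | step 3 | 2'-hydroxy-4',6'-bis(tert-butyldimethylsilyloxy)acetophenone | CC(=O)c1c(O)cc(O[Si](C)(C)C(C)(C)C)cc1O[Si](C)(C)C(C)(C)C
F5 | step 3 | 1-[2-hydroxy-4,6-bis(tert-butyldimethylsilyloxy)phenyl]-3-[3-(tert-butyldimethylsilyloxy)-2,4,5-trimethoxyphenyl]propane-1,3-dione | COc1cc(C(=O)CC(=O)c2c(O)cc(O[Si](C)(C)C(C)(C)C)cc2O[Si](C)(C)C(C)(C)C)c(OC)c(O[Si](C)(C)C(C)(C)C)c1OC
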